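The route rests on disconnecting the C13–C16 bond of ring D. In the target, ring D is an α-methylene cyclopentanone (C15 ketone on quaternary C8, C16=C17) whose α-carbon C16 is joined to bridgehead C13, and C13 lies β to C11, an epoxide carbon that can be carried as a ketone. A phosphine-catalysed Rauhut–Currier reaction therefore closes ring D, sets C13 and delivers the exocyclic enone in one operation. Its precursor is a bis-enone: a C8 vinyl ketone beside a ring C cyclohex-2-enone carrying the C9 oxygen, with ring A and the oxepane ring B complete. Ring C derives from a benzoate joined to C10 by enolate arylation and dearomatised by Birch alkylation.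

Key step: step 14

Remark: atoms carry ent-kaurane locants (C20 is the methyl on C10; ring A is C1–C5 and C10; ring B is the oxepane C5–C6–O–C7–C8–C9–C10; ring C is C8, C9, C11–C14; ring D is C8, C13–C16); C6 is treated as a labile acetal centre whose drawn configuration is assumed to be the thermodynamic one.

Step 1
Reactants: 1 2,4,4-trimethylcyclohex-2-en-1-one; 2 vinylmagnesium bromide
Product: 3 trimethyl{[(3R)-3-ethenyl-2,4,4-trimethylcyclohex-1-en-1-yl]oxy}silane
Conditions: CuBr·SMe2 (5 mol %), (R,Sp)- or (S,Rp)-1-[2-(diphenylphosphino)ferrocenyl]ethyldicyclohexylphosphine (6 mol %; the enantiomer that gives 3R), Me3SiCl, t-BuOMe/THF, −78 °C; Et3N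
Reagents that add atoms: chlorotrimethylsilane (C[Si](C)(C)Cl)
Why: Copper-catalysed asymmetric conjugate addition of a Grignard reagent with in situ silylation: the ferrocenyl diphosphine–copper complex selects the enone face to set C5 as R, and trapping as the silyl enol ether fixes the C1/C10 enolate regiochemistry for the next step.

Step 2
Reactants: 3 silyl enol ether; 4 methyl 2-bromo-3-methoxybenzoate
Product: 5 methyl 2-[(1R,6R)-6-ethenyl-1,5,5-trimethyl-2-oxocyclohexyl]-3-methoxybenzoate
Conditions: Pd2(dba)3 (2.5 mol %), P(t-Bu)3 (6 mol %), ZnF2 (0.6 equiv), DMF, 80 °C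
Reagents that add atoms: none
Why: Palladium-catalysed α-arylation of a silyl enol ether through its fluoride-released zinc enolate: only C10 can couple because the enolate is regiodefined, and the arylpalladium is delivered anti to the pseudo-axial C5 vinyl group, which sets the quaternary C10 with the aryl trans to vinyl and the methyl axial.

Step 3
Reactants: 5 α-aryl ketone
Product: 6 methyl 2-[(1R,6R)-6-ethenyl-3-hydroxy-1,5,5-trimethyl-2-oxocyclohex-3-en-1-yl]-3-methoxybenzoate
Conditions: SeO2, 1,4-dioxane/H2O, 90 °C
Reagents that add atoms: selenium dioxide (O=[Se]=O)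
Why: Riley oxidation: C2 is the only enolisable position of the ketone, so SeO2 gives the 1,2-dione, which rests as its C2 enol.

Step 4
Reactants: 6 diosphenol
Product: 8 C2-hydroxy benzo-δ-lactone trans-fused to ring A, via cis-diol methyl ester 7 (not isolated)
Conditions: NaBH4, CeCl3·7H2O, MeOH, −20 to 23 °C; then p-toluenesulfonic acid monohydrate (cat.), PhMe, 60 °C
Reagents that add atoms: none
Why: Luche-type borohydride reduction followed by acid-catalysed lactonisation: hydride reaches C1 and then C2 from the face opposite the syn-axial methyl groups on C10 and C4, giving the cis-diol on the C20 face, and only the equatorial C1 hydroxyl can close the six-membered lactone onto the ester.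

Step 5
Reactants: 8 hydroxy lactone
Product: 10 C6 dimethyl acetal of the lactone, via C6 aldehyde 9 (not isolated)
Conditions: O3, CH2Cl2/MeOH, −78 °C; Me2S; then HC(OMe)3, p-toluenesulfonic acid monohydrate (cat.), 23 °C
Reagents that add atoms: ozone ([O-][O+]=O); trimethyl orthoformate (COC(OC)OC)
Why: Ozonolysis with reductive work-up and acetalisation: the terminal alkene is the only ozone-reactive site (the acylated anisole ring is electron-poor), and C5, already in its more stable arrangement, is not at risk while the aldehyde is masked for the dissolving-metal step.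

Step 6
Reactants: 10 acetal lactone; 11 (triisopropylsiloxy)methyl chloride
Product: 13 C8-quaternary cyclohexa-1,4-diene lactone with C7 silyl ether, via dilithium dienolate 12 (not isolated)
Conditions: Li, NH3(l)/THF, t-BuOH (1 equiv), −78 °C; isoprene; NH3 removed; then 11, THF, −78 °C
Reagents that add atoms: none
Why: Birch reductive alkylation of a benzoate: reduction with protonation at C12 gives the lactone dienolate, and the α-chloro ether alkylates C8 on the face opposite the C10 methyl, which stands axial over the trans-fused lactone ring, so the new C7 arm is anti to C20 (the buried axial C2 alkoxide stays unalkylated).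

Step 7
Reactants: 13 silyl ether
Product: 14 C7 primary alcohol
Conditions: Bu4NF, THF, 0 °C
Reagents that add atoms: none
Why: Fluoride cleavage of the primary silyl ether frees the C7 hydroxyl under non-acidic conditions that spare the enol ether, lactone and acetal.

Step 8
Reactants: 14 hydroxy enol ether
Product: 16 C9-hydroxy C11-ketone with C13=C14, via methoxy-oxirane 15 (not isolated)
Conditions: VO(acac)2 (5 mol %), t-BuOOH, CH2Cl2, 0 °C; then aqueous oxalic acid on SiO2, CH2Cl2, 23 °C
Reagents that add atoms: tert-butyl hydroperoxide (CC(C)(C)OO); water (O)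
Why: Hydroxyl-directed vanadium-catalysed epoxidation of the enol ether (Rubottom-type α-hydroxylation) followed by mild hydrolysis: the homoallylic C7 hydroxyl delivers oxygen to its own face of the electron-rich C9=C11 bond, the face that the axial C10 methyl leaves open, and the labile methoxy-oxirane is hydrolysed to the ketone faster than the C6 acetal, which the rigid lactone also prevents from engaging either hydroxyl.

Step 9
Reactants: 16 β,γ-unsaturated ketone
Product: 17 conjugated C12=C13 enone
Conditions: 1,8-diazabicyclo[5.4.0]undec-7-ene (0.3 equiv), CH2Cl2, 23 °C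
Reagents that add atoms: none
Why: Base-catalysed prototropic shift through the C12 dienolate moves the alkene into conjugation with C11, the only conjugated position because C8 and C9 are fully substituted.

Step 10
Reactants: 17 triol enone
Product: 18 tris(triethylsilyl) ether at O7 O9 O2
Conditions: Et3SiOTf, 2,6-lutidine, CH2Cl2, −78 to 0 °C; MeOH quench
Reagents that add atoms: triethylsilyl trifluoromethanesulfonate (CC[Si](CC)(CC)OS(=O)(=O)C(F)(F)F)
Why: Silyl triflate silylation of all three hydroxyls: the tertiary C9 oxygen must be masked before the lactone is opened, since a free C9 hydroxyl would later capture C6 as a five-membered acetal, and the methanol quench returns any silyl-activated acetal to the dimethyl acetal.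

Step 11
Reactants: 18 silylated enone lactone; 2 vinylmagnesium bromide
Product: 20 ring-opened triol with C15 vinyl carbinol, via lactol 19 (not isolated)
Conditions: iBu2AlH, CH2Cl2, −78 °C; then CH2=CHMgBr, THF, −78 to 0 °C
Reagents that add atoms: none
Why: Hydride reduction of the lactone to the lactol (and 1,2-reduction of the enone) followed by Grignard addition to the ring-opened aldehyde: C11 is taken to the alcohol on purpose so that only C15 accepts the vinyl group, and both new carbinol centres are erased in the next step.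

Step 12
Reactants: 20 triol
Product: 21 bis-enone with free C1 hydroxyl
Conditions: MnO2 (activated, excess), CH2Cl2, 23 °C
Reagents that add atoms: none
Why: MnO2 oxidises only the two allylic alcohols, at C11 and C15, and leaves the saturated C1 hydroxyl and the silyl ethers untouched.

Step 13
Reactants: 21 bis-enone
Product: 22 oxepane methyl acetal bis-enone (Rauhut–Currier precursor)
Conditions: pyridinium p-toluenesulfonate (cat.), CH2Cl2/MeOH (20:1), 0 to 23 °C
Reagents that add atoms: none
Why: Acid-catalysed methanolysis of the primary silyl ether and transacetalisation: the freed C7 hydroxyl captures the C6 oxocarbenium ion to close the oxepane, the masked C9 oxygen and the geometrically remote C1 hydroxyl cannot compete, and C6 equilibrates to the more stable anomer.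

Step 14
Reactants: 22 vinyl ketone–cyclohexenone bis-enone
Product: 23 ring D α-methylene cyclopentanone with C11 ketone
Conditions: PMe3 (30 mol %), t-AmOH, 0.01 M, 23 °C
Reagents that add atoms: none
Why: PMe3 adds to C17 of the unhindered vinyl ketone to give a β-phosphonium enolate whose α-carbon C16 attacks C13 of the cyclohexenone, after which proton transfer from C16 to C12 and loss of PMe3 restore the C16=C17 alkene. The closest known reaction is the phosphine-catalysed Rauhut–Currier cycloisomerisation of bis-enones. Ring D closes in the 5-(enolendo)-exo-trig mode, the less favourable enolate geometry, which is tolerated here because the trans-fused oxepane holds the C8 acyl group axial on ring C, 1,3-diaxial to C13 and directly over its π-face. C13 is the only new stereocentre and is fixed by the tether, since C16 can reach only the face of ring C that carries C15. The step needs the phosphine to choose the vinyl ketone over the β-substituted cyclohexenone, which its open terminus secures, and it needs no competing hetero-Michael addition, which the substrate secures because C7 is tied up in the oxepane, O9 is silylated and the C1 hydroxyl points away from C15.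

Step 15
Reactants: 23 bis-silyl ether
Product: 24 C1 C2 C9 triol
Conditions: Bu4NF, AcOH, THF, 23 °C
Reagents that add atoms: none
Why: Buffered fluoride removes both triethylsilyl groups without acid, so the C9 hydroxyl is freed without giving the acetal a chance to migrate to it.

Step 16
Reactants: 24 triol
Product: 25 C1 C2 diacetate
Conditions: Ac2O, 4-(dimethylamino)pyridine (cat.), pyridine, 23 °C
Reagents that add atoms: acetic anhydride (CC(=O)OC(C)=O)
Why: Nucleophile-catalysed acetylation esterifies the two secondary hydroxyls, while the tertiary C9 hydroxyl between two quaternary carbons does not react.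

Step 17
Reactants: 25 diketone
Product: 26 C11 C15 diol
Conditions: NaBH4, CeCl3·7H2O, MeOH, −78 to −20 °C
Reagents that add atoms: none
Why: Luche reduction: the C15 enone is reduced 1,2 and the C11 ketone is attacked from the face of the C9 hydroxyl, the other face being covered by the C15–C16 bridge, so the C11 hydroxyl ends axial and trans to the C9 hydroxyl.

Step 18
Reactants: 26 diol
Product: 27 C15 enone with C11 hydroxyl
Conditions: MnO2 (activated), CH2Cl2, 23 °C
Reagents that add atoms: none
Why: MnO2 re-oxidises only the allylic C15 alcohol to the exo-methylene ketone.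

Step 19
Reactants: 27 C9 C11 diol
Product: 28 C11 mesylate
Conditions: MsCl, Et3N, CH2Cl2, −10 °C
Reagents that add atoms: methanesulfonyl chloride (CS(=O)(=O)Cl)
Why: Sulfonylation through sulfene takes the secondary C11 hydroxyl and leaves the tertiary C9 hydroxyl free.

Step 20
Reactants: 28 hydroxy mesylate
Product: 29 9,11-epoxide methyl acetal
Conditions: NaH, THF, 0 to 23 °C
Reagents that add atoms: none
Why: Intramolecular Williamson reaction (3-exo-tet): the C9 alkoxide and the C11 mesylate are trans-diaxial, so displacement with inversion at C11 closes the 9,11-epoxide on the face opposite the ring D bridge.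

Step 21
Reactants: 29 methyl acetal
Product: 30 CNP0224512.1
Conditions: AcOH/THF/H2O (3:1:1), 40 °C
Reagents that add atoms: water (O)
Why: Mild acid hydrolysis of the seven-membered mixed acetal: the cyclic oxocarbenium ion at C6 forms much more easily than the hindered epoxide opens, and now only the C7 oxygen can hold C6, so water gives the lactol as its thermodynamic anomer.

Compound list
1 | 2,4,4-trimethylcyclohex-2-en-1-one | CC1=CC(C)(C)CCC1=O | starting material
2 | vinylmagnesium bromide | C=C[Mg]Br | starting material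
3 | trimethyl{[(3R)-3-ethenyl-2,4,4-trimethylcyclohex-1-en-1-yl]oxy}silane | C=C[C@@H]1C(C)(C)CCC(O[Si](C)(C)C)=C1C | intermediate
4 | methyl 2-bromo-3-methoxybenzoate | COC(=O)c1cccc(OC)c1Br | starting material
5 | methyl 2-[(1R,6R)-6-ethenyl-1,5,5-trimethyl-2-oxocyclohexyl]-3-methoxybenzoate (aryl trans to vinyl) | C=C[C@@H]1C(C)(C)CCC(=O)[C@@]1(C)c1c(OC)cccc1C(=O)OC | intermediate
6 | methyl 2-[(1R,6R)-6-ethenyl-3-hydroxy-1,5,5-trimethyl-2-oxocyclohex-3-en-1-yl]-3-methoxybenzoate (diosphenol) | C=C[C@@H]1C(C)(C)C=C(O)C(=O)[C@@]1(C)c1c(OC)cccc1C(=O)OC | intermediate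
7 | cis-diol methyl ester: 5 with C1–OH and C2–OH in place of the ketone, both on the face of the C10 methyl | C=C[C@@H]1C(C)(C)C[C@H](O)[C@H](O)[C@@]1(C)c1c(OC)cccc1C(=O)OC | intermediate (not isolated)
8 | hydroxy lactone: benzo-δ-lactone C15(=O)–O–C1 trans-fused to ring A, C2–OH axial and cis to C1–O, C5 vinyl trans to the aryl ring | C=C[C@@H]1C(C)(C)C[C@H](O)[C@@H]2OC(=O)c3cccc(OC)c3[C@@]12C | intermediate
9 | C6 aldehyde: 8 with CHO in place of vinyl | O=C[C@@H]1C(C)(C)C[C@H](O)[C@@H]2OC(=O)c3cccc(OC)c3[C@@]12C | intermediate (not isolated)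
10 | C6 dimethyl acetal of 9 | COC(OC)[C@@H]1C(C)(C)C[C@H](O)[C@@H]2OC(=O)c3cccc(OC)c3[C@@]12C | intermediate
11 | (triisopropylsiloxy)methyl chloride | CC(C)[Si](OCCl)(C(C)C)C(C)C | starting material
12 | dilithium salt of the lactone dienolate (C8=C15 enolate, C9=C11 methyl enol ether, C13=C14) and C2 alkoxide | COC(OC)[C@@H]1C(C)(C)C[C@H]([O-])[C@@H]2OC([O-])=C3C=CCC(OC)=C3[C@@]12C.[Li+].[Li+] | intermediate (not isolated)
13 | Birch product: quaternary C8 bearing CH2OSi(iPr)3 (C7, anti to C20), lactone retained, C9=C11 methyl enol ether, C13=C14 | COC(OC)[C@@H]1C(C)(C)C[C@H](O)[C@@H]2OC(=O)[C@]3(CO[Si](C(C)C)(C(C)C)C(C)C)C=CCC(OC)=C3[C@@]12C | intermediate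
14 | C7 primary alcohol of 13 | COC(OC)[C@@H]1C(C)(C)C[C@H](O)[C@@H]2OC(=O)[C@]3(CO)C=CCC(OC)=C3[C@@]12C | intermediate
15 | C9–C11 methoxy-oxirane of 14, oxygen on the face of C7 | COC(OC)[C@@H]1C(C)(C)C[C@H](O)[C@@H]2OC(=O)[C@]3(CO)C=CC[C@@]4(OC)O[C@@]34[C@@]12C | intermediate (not isolated)
16 | α-hydroxy ketone: C9–OH cis to C7, C11 ketone, C13=C14, lactone and C6 dimethyl acetal retained | COC(OC)[C@@H]1C(C)(C)C[C@H](O)[C@@H]2OC(=O)[C@]3(CO)C=CCC(=O)[C@]3(O)[C@@]12C | intermediate
17 | conjugated isomer of 16 (C12=C13 enone) | COC(OC)[C@@H]1C(C)(C)C[C@H](O)[C@@H]2OC(=O)[C@]3(CO)CC=CC(=O)[C@]3(O)[C@@]12C | intermediate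
18 | tris(triethylsilyl) ether of 17 at O7, O9 and O2 | COC(OC)[C@@H]1C(C)(C)C[C@H](O[Si](CC)(CC)CC)[C@@H]2OC(=O)[C@]3(CO[Si](CC)(CC)CC)CC=CC(=O)[C@]3(O[Si](CC)(CC)CC)[C@@]12C | intermediate
19 | lactol (C15) and C11 allylic alcohol from 18, epimer mixtures at C15 and C11 | COC(OC)[C@@H]1C(C)(C)C[C@H](O[Si](CC)(CC)CC)[C@@H]2OC(O)[C@]3(CO[Si](CC)(CC)CC)CC=CC(O)[C@]3(O[Si](CC)(CC)CC)[C@@]12C | intermediate (not isolated)
20 | ring-opened triol: C15 vinyl carbinol, C11 allylic alcohol (both epimer mixtures), free C1–OH, three silyl ethers, C6 dimethyl acetal | COC(OC)[C@@H]1C(C)(C)C[C@H](O[Si](CC)(CC)CC)[C@H](O)[C@@]1(C)[C@@]2(O[Si](CC)(CC)CC)C(O)C=CC[C@@]2(CO[Si](CC)(CC)CC)C(O)C=C | intermediate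
21 | bis-enone: C15 vinyl ketone and C11 cyclohex-2-enone, free C1–OH, three silyl ethers, C6 dimethyl acetal | COC(OC)[C@@H]1C(C)(C)C[C@H](O[Si](CC)(CC)CC)[C@H](O)[C@@]1(C)[C@@]2(O[Si](CC)(CC)CC)C(=O)C=CC[C@@]2(CO[Si](CC)(CC)CC)C(=O)C=C | intermediate
22 | Rauhut–Currier precursor: oxepane methyl acetal (C7–O–C6), C8 vinyl ketone, ring C cyclohex-2-enone, C9–OSiEt3, C2–OSiEt3, C1–OH | C=CC(=O)[C@@]23CO[C@@H](OC)[C@@H]4C(C)(C)C[C@H](O[Si](CC)(CC)CC)[C@H](O)[C@@]4(C)[C@@]2(O[Si](CC)(CC)CC)C(=O)C=CC3 | intermediate
23 | Rauhut–Currier product: ring D α-methylene cyclopentanone (C16–C13 bond), C11 ketone, protecting groups as in 22 | C=C1C(=O)[C@@]23CO[C@@H](OC)[C@@H]4C(C)(C)C[C@H](O[Si](CC)(CC)CC)[C@H](O)[C@@]4(C)[C@@]2(O[Si](CC)(CC)CC)C(=O)C[C@@H]1C3 | intermediate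
24 | C1, C2, C9 triol of 23 | C=C1C(=O)[C@@]23CO[C@@H](OC)[C@@H]4C(C)(C)C[C@H](O)[C@H](O)[C@@]4(C)[C@@]2(O)C(=O)C[C@@H]1C3 | intermediate
25 | C1, C2 diacetate with free C9–OH | C=C1C(=O)[C@@]23CO[C@@H](OC)[C@@H]4C(C)(C)C[C@H](OC(C)=O)[C@H](OC(C)=O)[C@@]4(C)[C@@]2(O)C(=O)C[C@@H]1C3 | intermediate
26 | C11, C15 diol: C11–OH trans to C9–OH, C15 epimer mixture | C=C1C(O)[C@@]23CO[C@@H](OC)[C@@H]4C(C)(C)C[C@H](OC(C)=O)[C@H](OC(C)=O)[C@@]4(C)[C@@]2(O)[C@@H](O)C[C@@H]1C3 | intermediate
27 | C15 enone with trans C9, C11 diol | C=C1C(=O)[C@@]23CO[C@@H](OC)[C@@H]4C(C)(C)C[C@H](OC(C)=O)[C@H](OC(C)=O)[C@@]4(C)[C@@]2(O)[C@@H](O)C[C@@H]1C3 | intermediate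
28 | C11 mesylate of 27 | C=C1C(=O)[C@@]23CO[C@@H](OC)[C@@H]4C(C)(C)C[C@H](OC(C)=O)[C@H](OC(C)=O)[C@@]4(C)[C@@]2(O)[C@@H](OS(C)(=O)=O)C[C@@H]1C3 | intermediate
29 | 9,11-epoxide, C6 O-methyl acetal of the target | C=C1C(=O)[C@@]23CO[C@@H](OC)[C@@H]4C(C)(C)C[C@H](OC(C)=O)[C@H](OC(C)=O)[C@@]4(C)[C@]24O[C@@H]4C[C@@H]1C3 | intermediate
30 | CNP0224512.1 | C=C1C(=O)[C@@]23CO[C@@H](O)[C@@H]4C(C)(C)C[C@H](OC(C)=O)[C@H](OC(C)=O)[C@@]4(C)[C@]24O[C@@H]4C[C@@H]1C3 | target

Total step count: 21. Longest linear sequence: 21 steps, from 1 to 30; compounds 2, 4 and 11 are commercial inputs.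

Steps most likely to fail

Step 14, ring D closure. What may go wrong: the phosphonium enolate has to attack with its enolate double bond inside the forming five-membered ring, so reversible phosphine addition may lead to intermolecular coupling and oligomerisation of the vinyl ketone instead of closure. The fallback sets out from 22 and makes the same bond in a stoichiometric, sulfur-triggered tandem Michael–Michael addition. Me2AlSPh (CH2Cl2, −78 to 0 °C) should add thiolate to C17, and the aluminium enolate so formed, with the ring enone activated by the Lewis acid, should close onto C13 to give the ring-closed C17 phenyl sulfide F1. Oxidation with 3-chloroperbenzoic acid at −78 °C and warming with Et3N eliminates the sulfoxide and returns the route at 23.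

Step 2, arylation at C10. What may go wrong: coupling of the doubly ortho-substituted arylpalladium bromide with a tetrasubstituted enolate may be so slow that protodesilylation and hydrodebromination take over. The fallback sets out from 3 and uses metal-free nucleophilic aromatic substitution on an arene with a small, linear activating group. The potassium enolate (KOtBu, THF/DMF, 0 to 60 °C) is arylated by 2-fluoro-3-methoxybenzonitrile to give the nitrile ketone F2. SeO2 gives the diosphenol nitrile F3, and NaBH4/CeCl3·7H2O gives the cis-diol nitrile F4, whose C1 alkoxide adds to the nitrile to form the cyclic imidate F5. Aqueous HCl in THF hydrolyses F5 and returns the route at 8.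

Step 13, oxepane closure. What may go wrong: once the C7 hydroxyl is freed, its oxa-Michael addition to the neighbouring vinyl ketone (six-membered ring) may compete with capture of the C6 oxocarbenium ion. The fallback sets out from 21 and masks the vinyl ketone first. PhSH with catalytic Et3N (CH2Cl2, 0 °C) gives the β-phenylthio ketone F6, and pyridinium p-toluenesulfonate in CH2Cl2/MeOH then closes the oxepane to give the oxepane-closed β-phenylthio ketone F7. 3-Chloroperbenzoic acid at −78 °C followed by warming with Et3N regenerates the vinyl ketone by sulfoxide elimination and returns the route at 22.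

Further compounds
F1 | step 14 | ring-closed C17 phenyl sulfide: 23 with C16–H and C17H2–SPh in place of the C16=C17 alkene (C16 epimer mixture) | c1ccccc1SCC1C(=O)[C@@]23CO[C@@H](OC)[C@@H]4C(C)(C)C[C@H](O[Si](CC)(CC)CC)[C@H](O)[C@@]4(C)[C@@]2(O[Si](CC)(CC)CC)C(=O)C[C@@H]1C3
F2 | step 2 | 2-[(1R,6R)-6-ethenyl-1,5,5-trimethyl-2-oxocyclohexyl]-3-methoxybenzonitrile | C=C[C@@H]1C(C)(C)CCC(=O)[C@@]1(C)c1c(OC)cccc1C#N
F3 | step 2 | diosphenol nitrile: 6 with C≡N in place of CO2Me | C=C[C@@H]1C(C)(C)C=C(O)C(=O)[C@@]1(C)c1c(OC)cccc1C#N
F4 | step 2 | cis-diol nitrile: 7 with C≡N in place of CO2Me | C=C[C@@H]1C(C)(C)C[C@H](O)[C@H](O)[C@@]1(C)c1c(OC)cccc1C#N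
F5 | step 2 | cyclic imidate: 8 with C=NH in place of the lactone C=O | C=C[C@@H]1C(C)(C)C[C@H](O)[C@@H]2OC(=N)c3cccc(OC)c3[C@@]12C
F6 | step 13 | β-phenylthio ketone: 21 with C15(=O)–CH2–CH2–SPh in place of the vinyl ketone | COC(OC)[C@@H]1C(C)(C)C[C@H](O[Si](CC)(CC)CC)[C@H](O)[C@@]1(C)[C@@]2(O[Si](CC)(CC)CC)C(=O)C=CC[C@@]2(CO[Si](CC)(CC)CC)C(=O)CCSc1ccccc1
F7 | step 13 | oxepane-closed β-phenylthio ketone: 22 with C15(=O)–CH2–CH2–SPh in place of the vinyl ketone | c1ccccc1SCCC(=O)[C@@]23CO[C@@H](OC)[C@@H]4C(C)(C)C[C@H](O[Si](CC)(CC)CC)[C@H](O)[C@@]4(C)[C@@]2(O[Si](CC)(CC)CC)C(=O)C=CC3
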